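**Retrosynthetic overview**
- The target is opened at C13–C14: a C16 aldehyde of the clerodane core is α-alkylated with ethenyl icosanoate, which sets C13 and places the ester on O15, and the aldehyde is then reduced.
- The aldehyde comes from hydroformylation of a C9 allyl group; the C3=C4 alkene and C18 come from the enol triflate of a 4-ketone by methyl cross-coupling.
- The 4-keto trans-decalin comes from a Prins cyclisation followed by a 1,2-hydride and a 1,2-methyl (semipinacol) shift of a cyclohexenyl methyl ketone. Ring A is formed second, onto ring B, and C5 and C10 are set here.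
- Ring B (C8, C9) comes from 2-methylcyclohex-2-enone by asymmetric conjugate methylation and enolate allylation, then enol triflate and Negishi coupling with a 4-oxopentylzinc reagent.
- Icosanoate comes from oct-1-yne, 1,6-dibromohexane and hex-5-ynoic acid, followed by hydrogenation and transvinylation.

Assumption: the acyl chain is read as icosanoyl (C20), and each chiral ligand or catalyst is used as the antipode that gives the stated configuration.

**Route**

Step 1
Reactants: 1 2-methylcyclohex-2-en-1-one; 2 3-bromoprop-1-ene (allyl bromide)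
Product: 4 (2S,3R)-2,3-dimethyl-2-(prop-2-en-1-yl)cyclohexan-1-one, via dimethylaluminium enolate 3 (not isolated)
Conditions: Cu(OTf)2 (2 mol%), chiral phosphoramidite (4 mol%), Me3Al, Et2O, −30 °C; then MeLi, THF/HMPA, 2, −30 → 0 °C
Reagents that add atoms: trimethylaluminium C[Al](C)C
Why: Copper-catalysed asymmetric conjugate addition sets C8 (3R) under ligand control, and the aluminate enolate is allylated anti to the new methyl (one-pot conjugate addition–enolate alkylation), which fixes the C9 quaternary centre with the two methyls cis.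

Step 2
Reactants: 4 (2S,3R)-2,3-dimethyl-2-(prop-2-en-1-yl)cyclohexan-1-one
Product: 6 (5R,6S)-5,6-dimethyl-6-(prop-2-en-1-yl)cyclohex-1-en-1-yl trifluoromethanesulfonate, via lithium enolate 5 (not isolated)
Conditions: LDA, THF, −78 °C; PhNTf2, −78 → 0 °C
Reagents that add atoms: N-phenylbis(trifluoromethanesulfonimide) O=S(=O)(N(c1ccccc1)S(=O)(=O)C(F)(F)F)C(F)(F)F
Why: The ketone can enolise only away from the quaternary carbon, so enolate O-triflation gives one regioisomer and leaves both stereocentres untouched.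

Step 3
Reactants: 6 (5R,6S)-5,6-dimethyl-6-(prop-2-en-1-yl)cyclohex-1-en-1-yl trifluoromethanesulfonate; 7 5-bromopentan-2-one
Product: 9 5-[(5R,6S)-5,6-dimethyl-6-(prop-2-en-1-yl)cyclohex-1-en-1-yl]pentan-2-one, via organozinc bromide 8 (not isolated)
Conditions: 7, Zn dust, I2 (5 mol%), DMA, 60 °C; then 6, Pd(OAc)2 (3 mol%), SPhos (6 mol%), THF/DMA, 50 °C
Reagents that add atoms: none
Why: Negishi sp2–sp3 cross-coupling of the alkenyl triflate with a ketone-tolerant alkylzinc halide attaches C1–C4 and C19 at C10 and keeps the C5=C10 alkene in place.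

Step 4
Reactants: 9 5-[(5R,6S)-5,6-dimethyl-6-(prop-2-en-1-yl)cyclohex-1-en-1-yl]pentan-2-one
Product: 10 (4aR,5S,6R,8aR)-5,6,8a-trimethyl-5-(prop-2-en-1-yl)-3,4,4a,5,6,7,8,8a-octahydronaphthalen-1(2H)-one
Conditions: MeAlCl2 (2.2 equiv), CH2Cl2, −78 → 0 °C
Reagents that add atoms: none
Why: Lewis-acid Prins cyclisation of the ketone carbon onto C5 (chair-like, C17 equatorial) gives the tertiary C10 cation; a suprafacial 1,2-hydride shift (C5→C10) and an anti 1,2-methyl shift from the aluminium carbinolate carbon (C4→C5, semipinacol) then regenerate the ketone, so H10 and the C5 methyl end up trans (alkylaluminium-halide Prins/1,2-shift cascade of olefinic carbonyl compounds).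

Step 5
Reactants: 10 (4aR,5S,6R,8aR)-5,6,8a-trimethyl-5-(prop-2-en-1-yl)-3,4,4a,5,6,7,8,8a-octahydronaphthalen-1(2H)-one
Product: 12 (4aR,5S,6R,8aR)-5,6,8a-trimethyl-5-(prop-2-en-1-yl)-3,4,4a,5,6,7,8,8a-octahydronaphthalen-1-yl trifluoromethanesulfonate, via lithium enolate 11 (not isolated)
Conditions: LDA, THF, −78 °C; PhNTf2, −78 → 0 °C
Reagents that add atoms: N-phenylbis(trifluoromethanesulfonimide) O=S(=O)(N(c1ccccc1)S(=O)(=O)C(F)(F)F)C(F)(F)F
Why: C5 is quaternary, so enolate O-triflation can only give the C3=C4 enol triflate.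

Step 6
Reactants: 12 (4aR,5S,6R,8aR)-5,6,8a-trimethyl-5-(prop-2-en-1-yl)-3,4,4a,5,6,7,8,8a-octahydronaphthalen-1-yl trifluoromethanesulfonate
Product: 13 (1S,2R,4aR,8aR)-1,2,4a,5-tetramethyl-1-(prop-2-en-1-yl)-1,2,3,4,4a,7,8,8a-octahydronaphthalene
Conditions: MeMgBr, Fe(acac)3 (5 mol%), THF/NMP, −20 → 0 °C
Reagents that add atoms: methylmagnesium bromide C[Mg]Br
Why: Iron-catalysed Kumada-type coupling of the alkenyl triflate adds C18 and fixes the C3=C4 alkene without an acidic step that could reverse the methyl shift.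

Step 7
Reactants: 13 (1S,2R,4aR,8aR)-1,2,4a,5-tetramethyl-1-(prop-2-en-1-yl)-1,2,3,4,4a,7,8,8a-octahydronaphthalene
Product: 14 4-[(1S,2R,4aR,8aR)-1,2,4a,5-tetramethyl-1,2,3,4,4a,7,8,8a-octahydronaphthalen-1-yl]butanal
Conditions: Rh(acac)(CO)2 (1 mol%), Xantphos (2 mol%), CO/H2 (1:1, 10 bar), toluene, 70 °C
Reagents that add atoms: carbon monoxide [C-]#[O+]
Why: Linear-selective rhodium hydroformylation converts the monosubstituted alkene into the C16 aldehyde, while the hindered trisubstituted ring alkene does not react.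

Step 8
Reactants: 15 oct-1-yne; 16 1,6-dibromohexane
Product: 18 1-bromotetradec-7-yne, via lithium octynide 17 (not isolated)
Conditions: n-BuLi, THF/DMPU, −78 °C; 16 (4 equiv), −78 → 25 °C
Reagents that add atoms: none
Why: SN2 alkylation of the lithium acetylide with excess dibromide stops at mono-alkylation.

Step 9
Reactants: 18 1-bromotetradec-7-yne; 19 hex-5-ynoic acid
Product: 21 icosa-5,13-diynoic acid, via dilithium alkynoate 20 (not isolated)
Conditions: n-BuLi (2.2 equiv), THF/HMPA, −78 → 0 °C; 18, 25 °C; HCl work-up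
Reagents that add atoms: none
Why: The carboxylate/acetylide dianion alkylates at the acetylide carbon only (acetylide alkylation), which completes the C20 chain.

Step 10
Reactants: 21 icosa-5,13-diynoic acid
Product: 22 icosanoic acid
Conditions: H2 (1 atm), 10% Pd/C, EtOAc, 25 °C
Reagents that add atoms: none
Why: Heterogeneous catalytic hydrogenation saturates both alkynes.

Step 11
Reactants: 22 icosanoic acid; 23 ethenyl acetate
Product: 24 ethenyl icosanoate
Conditions: Pd(OAc)2 (5 mol%), KOH (10 mol%), 23 as solvent, 40 °C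
Reagents that add atoms: none
Why: Palladium(II)-catalysed transvinylation is driven by the large excess of vinyl acetate.

Step 12
Reactants: 14 4-[(1S,2R,4aR,8aR)-1,2,4a,5-tetramethyl-1,2,3,4,4a,7,8,8a-octahydronaphthalen-1-yl]butanal; 24 ethenyl icosanoate
Product: 26 (3R)-3-(hydroxymethyl)-5-[(1S,2R,4aR,8aR)-1,2,4a,5-tetramethyl-1,2,3,4,4a,7,8,8a-octahydronaphthalen-1-yl]pentyl icosanoate, via formyl ester 25 (not isolated)
Conditions: 24 (3 equiv), Ir(Fmppy)2(dtbbpy)PF6 (1 mol%), chiral imidazolidinone·TFA (20 mol%), 2,4,6-iPr3C6H2SH (10 mol%), DME, blue LEDs, 0 °C; then NaBH4, EtOH, −20 °C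
Reagents that add atoms: none
Why: Proposed new method: enantioselective anti-Markovnikov α-hydroalkylation of an aldehyde with a vinyl ester by merged photoredox, enamine and thiol hydrogen-atom-transfer catalysis, in which the electrophilic 3π-electron enaminyl radical cation adds to the CH2 end of the vinyl ester, the α-acyloxyalkyl radical is quenched by the thiol faster than it can telomerise, the imidazolidinone shields one enamine face to set C13 (R) and the acyloxy group lands on C15 by construction, after which borohydride reduces only the aldehyde; the closest known chemistry is the triple-catalytic α-alkylation of aldehydes with simple alkenes and radical additions to vinyl esters.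

**Compound list**
1 | 2-methylcyclohex-2-en-1-one | CC1=CCCCC1=O | starting material
2 | 3-bromoprop-1-ene (allyl bromide) | C=CCBr | starting material
3 | [(3R)-2,3-dimethylcyclohex-1-en-1-yl]oxy(dimethyl)alumane | CC1=C(O[Al](C)C)CCC[C@H]1C | intermediate
4 | (2S,3R)-2,3-dimethyl-2-(prop-2-en-1-yl)cyclohexan-1-one | C=CC[C@@]1(C)[C@H](C)CCCC1=O | intermediate
5 | lithium (5R,6S)-5,6-dimethyl-6-(prop-2-en-1-yl)cyclohex-1-en-1-olate | C=CC[C@@]1(C)[C@H](C)CCC=C1O[Li] | intermediate
6 | (5R,6S)-5,6-dimethyl-6-(prop-2-en-1-yl)cyclohex-1-en-1-yl trifluoromethanesulfonate | C=CC[C@@]1(C)[C@H](C)CCC=C1OS(=O)(=O)C(F)(F)F | intermediate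
7 | 5-bromopentan-2-one | CC(=O)CCCBr | starting material
8 | bromo(4-oxopentyl)zinc | CC(=O)CCC[Zn]Br | intermediate
9 | 5-[(5R,6S)-5,6-dimethyl-6-(prop-2-en-1-yl)cyclohex-1-en-1-yl]pentan-2-one | C=CC[C@@]1(C)[C@H](C)CCC=C1CCCC(C)=O | intermediate
10 | (4aR,5S,6R,8aR)-5,6,8a-trimethyl-5-(prop-2-en-1-yl)-3,4,4a,5,6,7,8,8a-octahydronaphthalen-1(2H)-one | C=CC[C@@]1(C)[C@H](C)CC[C@@]2(C)C(=O)CCC[C@H]12 | intermediate
11 | lithium (4aR,5S,6R,8aR)-5,6,8a-trimethyl-5-(prop-2-en-1-yl)-3,4,4a,5,6,7,8,8a-octahydronaphthalen-1-olate | C=CC[C@@]1(C)[C@H](C)CC[C@@]2(C)C(O[Li])=CCC[C@H]12 | intermediate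
12 | (4aR,5S,6R,8aR)-5,6,8a-trimethyl-5-(prop-2-en-1-yl)-3,4,4a,5,6,7,8,8a-octahydronaphthalen-1-yl trifluoromethanesulfonate | C=CC[C@@]1(C)[C@H](C)CC[C@@]2(C)C(OS(=O)(=O)C(F)(F)F)=CCC[C@H]12 | intermediate
13 | (1S,2R,4aR,8aR)-1,2,4a,5-tetramethyl-1-(prop-2-en-1-yl)-1,2,3,4,4a,7,8,8a-octahydronaphthalene | C=CC[C@@]1(C)[C@H](C)CC[C@@]2(C)C(C)=CCC[C@H]12 | intermediate
14 | 4-[(1S,2R,4aR,8aR)-1,2,4a,5-tetramethyl-1,2,3,4,4a,7,8,8a-octahydronaphthalen-1-yl]butanal | O=CCCC[C@@]1(C)[C@H](C)CC[C@@]2(C)C(C)=CCC[C@H]12 | intermediate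
15 | oct-1-yne | CCCCCCC#C | starting material
16 | 1,6-dibromohexane | BrCCCCCCBr | starting material
17 | lithium oct-1-yn-1-ide | CCCCCCC#C[Li] | intermediate
18 | 1-bromotetradec-7-yne | CCCCCCC#CCCCCCCBr | intermediate
19 | hex-5-ynoic acid | C#CCCCC(=O)O | starting material
20 | lithium 6-lithiohex-5-ynoate | [Li]C#CCCCC(=O)O[Li] | intermediate
21 | icosa-5,13-diynoic acid | CCCCCCC#CCCCCCCC#CCCCC(=O)O | intermediate
22 | icosanoic acid | CCCCCCCCCCCCCCCCCCCC(=O)O | intermediate
23 | ethenyl acetate (vinyl acetate) | CC(=O)OC=C | starting material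
24 | ethenyl icosanoate | CCCCCCCCCCCCCCCCCCCC(=O)OC=C | intermediate
25 | (3R)-3-formyl-5-[(1S,2R,4aR,8aR)-1,2,4a,5-tetramethyl-1,2,3,4,4a,7,8,8a-octahydronaphthalen-1-yl]pentyl icosanoate | CCCCCCCCCCCCCCCCCCCC(=O)OCC[C@H](C=O)CC[C@@]1(C)[C@H](C)CC[C@@]2(C)C(C)=CCC[C@H]12 | intermediate
26 | (3R)-3-(hydroxymethyl)-5-[(1S,2R,4aR,8aR)-1,2,4a,5-tetramethyl-1,2,3,4,4a,7,8,8a-octahydronaphthalen-1-yl]pentyl icosanoate | CCCCCCCCCCCCCCCCCCCC(=O)OCC[C@H](CO)CC[C@@]1(C)[C@H](C)CC[C@@]2(C)C(C)=CCC[C@H]12 | target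

**Totals**
Total step count: 12. Longest linear sequence: 8 steps (steps 1–7, then 12); the icosanoate branch (steps 8–11) joins at step 12.

**Three steps most likely to fail**

Step 4 (Prins / 1,2-H / 1,2-Me cascade). It may stop at the ene-type alcohol or a chlorohydrin, close on the other alkene face, or lose material through a competing shift from C9. The fallback sets out from 9 and comes back at 10. It separates ring closure from the shifts. Me2AlCl (1.5 equiv, CH2Cl2, −78 °C), a proton-scavenging Lewis acid, carries out only the Prins/ene closure and gives the isolable homoallylic alcohol (1S,5S,6R,8aS)-1,5,6-trimethyl-5-(prop-2-en-1-yl)-1,2,3,5,6,7,8,8a-octahydronaphthalen-1-ol F2, which can be freed from epimers. A separate Brønsted-acid step (TfOH 5 mol%, HFIP/CH2Cl2, −20 °C) then protonates its ring alkene to regenerate the ring-fusion cation, and the hydride and methyl shifts give 10.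

Step 12 (the proposed new α-hydroalkylation). The enaminyl radical cation may add poorly to the vinyl ester, the ee may be low, or acyl transfer may occur during the reduction. The fallback uses known chemistry, sets out from 13 and comes back at 26.
- Cross-metathesis of 13 with commercial 3-methylideneoxolan-2-one (C=C1CCOC1=O; Hoveyda–Grubbs II, 2,6-dichlorobenzoquinone, CH2Cl2, 40 °C) gives (3E)-3-{2-[(1S,2R,4aR,8aR)-1,2,4a,5-tetramethyl-1,2,3,4,4a,7,8,8a-octahydronaphthalen-1-yl]ethylidene}oxolan-2-one F3.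
- Ru(OAc)2(BINAP)-catalysed asymmetric hydrogenation (H2 50 bar, MeOH/CH2Cl2) reduces only the conjugated exocyclic alkene and gives (3R)-3-{2-[(1S,2R,4aR,8aR)-1,2,4a,5-tetramethyl-1,2,3,4,4a,7,8,8a-octahydronaphthalen-1-yl]ethyl}oxolan-2-one F4.
- LiAlH4 (THF, 0 °C) opens the lactone to (2R)-2-{2-[(1S,2R,4aR,8aR)-1,2,4a,5-tetramethyl-1,2,3,4,4a,7,8,8a-octahydronaphthalen-1-yl]ethyl}butane-1,4-diol F5.
- Lipase acylation (immobilised CAL-B, 24, MTBE, 30 °C) esterifies the unbranched C15 hydroxyl in preference to the β-branched C16 hydroxyl and gives 26.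

Step 1 (one-pot conjugate methylation and allylation). The aluminium enolate may alkylate sluggishly or with poor diastereoselectivity at the quaternary centre. The fallback sets out from 1 and comes back at 4. The same copper-catalysed Me3Al addition is quenched with TMSOTf/Et3N to isolate [(3R)-2,3-dimethylcyclohex-1-en-1-yl]oxy(trimethyl)silane F1. The quaternary centre is then made by palladium-catalysed Tsuji allylation (Pd2(dba)3, (R)-t-Bu-PHOX, Bu4N[Ph3SiF2], allyl methyl carbonate C=CCOC(=O)OC, THF, 25 °C), so that a π-allylpalladium enolate under ligand and substrate control replaces the SN2 alkylation.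

**Further compounds**
F1 | step 1 | [(3R)-2,3-dimethylcyclohex-1-en-1-yl]oxy(trimethyl)silane | CC1=C(O[Si](C)(C)C)CCC[C@H]1C
F2 | step 4 | (1S,5S,6R,8aS)-1,5,6-trimethyl-5-(prop-2-en-1-yl)-1,2,3,5,6,7,8,8a-octahydronaphthalen-1-ol | C=CC[C@@]1(C)[C@H](C)CC[C@H]2C1=CCC[C@]2(C)O
F3 | step 12 | (3E)-3-{2-[(1S,2R,4aR,8aR)-1,2,4a,5-tetramethyl-1,2,3,4,4a,7,8,8a-octahydronaphthalen-1-yl]ethylidene}oxolan-2-one | O=C3OCC/C3=C\C[C@@]1(C)[C@H](C)CC[C@@]2(C)C(C)=CCC[C@H]12
F4 | step 12 | (3R)-3-{2-[(1S,2R,4aR,8aR)-1,2,4a,5-tetramethyl-1,2,3,4,4a,7,8,8a-octahydronaphthalen-1-yl]ethyl}oxolan-2-one | O=C3OCC[C@H]3CC[C@@]1(C)[C@H](C)CC[C@@]2(C)C(C)=CCC[C@H]12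
F5 | step 12 | (2R)-2-{2-[(1S,2R,4aR,8aR)-1,2,4a,5-tetramethyl-1,2,3,4,4a,7,8,8a-octahydronaphthalen-1-yl]ethyl}butane-1,4-diol | OCC[C@H](CO)CC[C@@]1(C)[C@H](C)CC[C@@]2(C)C(C)=CCC[C@H]12
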